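Numbering: side chain C1 (benzylic CH2) to C13, C2 the acetoxy carbon, C8 the carbinol carbon; arene C1' (bears C1), C3' (OH), C5' (OMe).
Enabling feature: on the benzene ring the C3' hydroxyl, the C5' methoxyl and the C1 methylene sit mutually meta and the two oxygens differ, which is what a 3-alkylcyclobutenone and methoxyacetylene assemble directly.
Retrosynthetic cuts: the C8–O silyl ether; arene bonds C3'–C4', C5'–C6' and C2'–C3' (benzannulation); the four-membered ring (terminal alkyne + dichloroketene); then C1–C1', C3–C4 and C5–C6.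
Forward order: C5–C6 (acetylide + ethylene oxide), C3–C4 (Grignard + epichlorohydrin), C1–C1' (acetylide + epoxide), acetate, cyclobutenone ring, benzene ring, desilylation.
Stereochemistry: C8 (S) comes from (S)-1-octyn-3-ol and C2 (R) from (R)-epichlorohydrin; no later step makes or breaks a bond at either centre.

Key step: step 11

Assumption: methoxyacetylene is taken as not purchasable in usable form, so it is prepared fresh from chloroacetaldehyde dimethyl acetal (step 10) and used as a cold toluene solution.

Step 1
Reactants: 1 (S)-1-octyn-3-ol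
Product: 2 (S)-tert-butyldimethyl(oct-1-yn-3-yloxy)silane
Conditions: TBSCl, imidazole, DMF, rt
Reagents that add atoms: tert-butyldimethylsilyl chloride, CC(C)(C)[Si](C)(C)Cl
Why: Standard imidazole-promoted silylation of a secondary propargylic alcohol, which does not touch the carbinol carbon, so the future C8 keeps its S configuration.

Step 2
Reactants: 2 (S)-tert-butyldimethyl(oct-1-yn-3-yloxy)silane; 3 ethylene oxide
Product: 5 (S)-5-(tert-butyldimethylsilyloxy)dec-3-yn-1-ol, via lithium acetylide 4 (not isolated)
Conditions: n-BuLi, THF, −78 °C; BF3·OEt2, then 3, −78 °C; aq. NH4Cl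
Reagents that add atoms: none
Why: Yamaguchi–Hirao alkynylation, in which the lithium acetylide activated by BF3·OEt2 opens ethylene oxide at −78 °C to form the C5–C6 bond and place the hydroxyl on C4, while the silyl ether and the propargylic C–H are inert.

Step 3
Reactants: 5 (S)-5-(tert-butyldimethylsilyloxy)dec-3-yn-1-ol
Product: 6 (S)-5-(tert-butyldimethylsilyloxy)decan-1-ol
Conditions: H2 (1 atm), Pd/C, EtOAc, rt
Reagents that add atoms: none
Why: Heterogeneous catalytic hydrogenation saturates the alkyne to the C6–C7 ethylene unit; in a neutral aprotic solvent the silyl ether and the stereocentre are unaffected.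

Step 4
Reactants: 6 (S)-5-(tert-butyldimethylsilyloxy)decan-1-ol
Product: 7 (S)-(1-bromodecan-5-yloxy)(tert-butyl)dimethylsilane
Conditions: CBr4, PPh3, CH2Cl2, 0 °C
Reagents that add atoms: carbon tetrabromide, BrC(Br)(Br)Br
Why: Appel bromination converts the primary alcohol into the bromide under nearly neutral conditions that a secondary silyl ether tolerates.

Step 5
Reactants: 7 (S)-(1-bromodecan-5-yloxy)(tert-butyl)dimethylsilane; 8 (R)-epichlorohydrin
Product: 10 (2R,8S)-8-(tert-butyldimethylsilyloxy)-1-chlorotridecan-2-ol, via Grignard reagent 9 (not isolated)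
Conditions: Mg, THF, rt; then CuI (10 mol %), 8, THF, −40 → −20 °C; aq. NH4Cl
Reagents that add atoms: none
Why: Copper-catalysed Grignard opening of a terminal epoxide, in which the organocopper species attacks the unsubstituted ring carbon of 8 much faster than it displaces chloride at low temperature, forming C3–C4; no bond to the stereocentre is touched, so the R centre of 8 becomes C2 (R).

Step 6
Reactants: 10 (2R,8S)-8-(tert-butyldimethylsilyloxy)-1-chlorotridecan-2-ol; 11 lithium acetylide–ethylenediamine complex (LiC≡CH·H2NCH2CH2NH2)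
Product: 13 (4R,10S)-10-(tert-butyldimethylsilyloxy)pentadec-1-yn-4-ol, via epoxide 12 (not isolated)
Conditions: 11 (3.5 equiv), DMSO, 0 °C → rt; aq. NH4Cl
Reagents that add atoms: none
Why: Tandem Williamson epoxide closure and acetylide opening, in which the first equivalent of 11 deprotonates the chlorohydrin to close terminal epoxide 12 and a second equivalent opens 12 at its CH2 carbon by SN2 to form the C1–C1' bond, both events leaving C2 (R) untouched.

Step 7
Reactants: 13 (4R,10S)-10-(tert-butyldimethylsilyloxy)pentadec-1-yn-4-ol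
Product: 14 (4R,10S)-10-(tert-butyldimethylsilyloxy)pentadec-1-yn-4-yl acetate
Conditions: Ac2O, pyridine, DMAP (cat.), CH2Cl2, rt
Reagents that add atoms: acetic anhydride, CC(=O)OC(C)=O
Why: DMAP-catalysed acylation of the secondary alcohol installs the C2 acetate of the target with retention, and the ester also masks this oxygen during the ketene chemistry.

Step 8
Reactants: 14 (4R,10S)-10-(tert-butyldimethylsilyloxy)pentadec-1-yn-4-yl acetate; 15 trichloroacetyl chloride
Product: 17 (2R,8S)-8-(tert-butyldimethylsilyloxy)-1-(4,4-dichloro-3-oxocyclobut-1-en-1-yl)tridecan-2-yl acetate, via dichloroketene 16 (not isolated)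
Conditions: 15 (slow addition), Zn–Cu couple, Et2O/DME, rt
Reagents that add atoms: none
Why: Ketene–alkyne [2+2] cycloaddition, in which dichloroketene made in the flask by zinc dechlorination of 15 adds to the terminal alkyne with its carbonyl carbon bonding to the terminal CH, giving the 3-alkyl-4,4-dichlorocyclobutenone; DME binds the ZnCl2 formed so the silyl ether and acetate should persist.

Step 9
Reactants: 17 (2R,8S)-8-(tert-butyldimethylsilyloxy)-1-(4,4-dichloro-3-oxocyclobut-1-en-1-yl)tridecan-2-yl acetate
Product: 18 (2R,8S)-8-(tert-butyldimethylsilyloxy)-1-(3-oxocyclobut-1-en-1-yl)tridecan-2-yl acetate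
Conditions: Zn dust, AcOH, TMEDA, EtOH, 0 °C
Reagents that add atoms: none
Why: Reductive dehalogenation of an α,α-dichloroketone by zinc in amine-buffered acetic acid, the standard way to strip dichloroketene adducts to cyclobutenones; at 0 °C the medium is too weakly basic to cause vinylogous elimination of the C2 acetate.

Step 10
Reactants: 19 chloroacetaldehyde dimethyl acetal
Product: 21 methoxyacetylene, via sodium methoxyacetylide 20 (not isolated)
Conditions: NaNH2 (3 equiv), liquid NH3, −33 °C; NH3 evaporated; cold saturated aq. NaCl, −20 °C; distilled into toluene at −78 °C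
Reagents that add atoms: none
Why: Twofold base-induced elimination (methanol, then HCl) by NaNH2 gives the sodium acetylide, which is protonated on aqueous quench; this is the classical preparation of the volatile ynol ether.

Step 11
Reactants: 18 (2R,8S)-8-(tert-butyldimethylsilyloxy)-1-(3-oxocyclobut-1-en-1-yl)tridecan-2-yl acetate; 21 methoxyacetylene
Product: 26 (2R,8S)-8-(tert-butyldimethylsilyloxy)-1-(3-hydroxy-5-methoxyphenyl)tridecan-2-yl acetate, via vinylketene 22 (not isolated), via 2-vinylcyclobutenone 23 (not isolated), via dienylketene 24 (not isolated), via cyclohexadienone 25 (not isolated)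
Conditions: 21 (3 equiv), toluene, 80 °C, sealed tube
Reagents that add atoms: none
Why: Heating opens 18 by conrotatory 4π electrocyclic cleavage of its C(=O)–CH2 bond to vinylketene 22, whose ketene C=C adds 21 in a [2+2] cycloaddition to give the four-membered 2-vinylcyclobutenone 23; this opens reversibly to dienylketene 24, which closes the six-membered carbocycle by thermal disrotatory 6π electrocyclization between the ketene carbon and the terminal methylene (re-forming C2'–C3') to dienone 25, and enolization gives the phenol. The cascade is the Danheiser benzannulation, established for 3-alkylcyclobutenones and alkoxyacetylenes as a route to 5-alkylresorcinol monoethers. No stereocentre is created: the transiently stereogenic ring carbon of 23 becomes aromatic, and C2 and C8 lie outside the reacting π system under neutral thermal conditions. The selectivity needed is the orientation of the [2+2] step, and it is secured by the polarity of the ynol ether, whose unsubstituted nucleophilic carbon bonds to the electrophilic ketene carbonyl carbon (C3'–C4') while the methoxy-bearing carbon bonds to the ketene α-carbon (C5'–C6'), so OMe ends meta to both the C3' hydroxyl and the side chain. An excess of 21 keeps interception of the ketenes by the product phenol low.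

Step 12
Reactants: 26 (2R,8S)-8-(tert-butyldimethylsilyloxy)-1-(3-hydroxy-5-methoxyphenyl)tridecan-2-yl acetate
Product: 27 (2R,8S)-8-hydroxy-1-(3-hydroxy-5-methoxyphenyl)tridecan-2-yl acetate
Conditions: HF·pyridine, pyridine, THF, 0 °C → rt
Reagents that add atoms: none
Why: Fluoride-mediated desilylation in a buffered, non-basic medium cleaves the secondary Si–O bond while the acetate and phenol are inert, and the 1,7-relationship of C2–OAc to C8–OH rules out acyl migration.

Compound list

1 | (S)-1-octyn-3-ol | CCCCC[C@H](O)C#C | starting material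
2 | (S)-tert-butyldimethyl(oct-1-yn-3-yloxy)silane | CCCCC[C@H](O[Si](C)(C)C(C)(C)C)C#C | intermediate
3 | ethylene oxide | C1CO1 | starting material
4 | lithium (S)-3-(tert-butyldimethylsilyloxy)oct-1-yn-1-ide | CCCCC[C@H](O[Si](C)(C)C(C)(C)C)C#C[Li] | intermediate
5 | (S)-5-(tert-butyldimethylsilyloxy)dec-3-yn-1-ol | CCCCC[C@H](O[Si](C)(C)C(C)(C)C)C#CCCO | intermediate
6 | (S)-5-(tert-butyldimethylsilyloxy)decan-1-ol | CCCCC[C@H](O[Si](C)(C)C(C)(C)C)CCCCO | intermediate
7 | (S)-(1-bromodecan-5-yloxy)(tert-butyl)dimethylsilane | CCCCC[C@H](O[Si](C)(C)C(C)(C)C)CCCCBr | intermediate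
8 | (R)-epichlorohydrin | ClC[C@H]1CO1 | starting material
9 | [(S)-5-(tert-butyldimethylsilyloxy)decyl]magnesium bromide | CCCCC[C@H](O[Si](C)(C)C(C)(C)C)CCCC[Mg]Br | intermediate
10 | (2R,8S)-8-(tert-butyldimethylsilyloxy)-1-chlorotridecan-2-ol | CCCCC[C@H](O[Si](C)(C)C(C)(C)C)CCCCC[C@H](CCl)O | intermediate
11 | lithium acetylide–ethylenediamine complex | [Li]C#C.NCCN | starting material
12 | (R)-2-[(S)-6-(tert-butyldimethylsilyloxy)undecyl]oxirane | CCCCC[C@H](O[Si](C)(C)C(C)(C)C)CCCCC[C@@H]1CO1 | intermediate
13 | (4R,10S)-10-(tert-butyldimethylsilyloxy)pentadec-1-yn-4-ol | CCCCC[C@H](O[Si](C)(C)C(C)(C)C)CCCCC[C@H](CC#C)O | intermediate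
14 | (4R,10S)-10-(tert-butyldimethylsilyloxy)pentadec-1-yn-4-yl acetate | CCCCC[C@H](O[Si](C)(C)C(C)(C)C)CCCCC[C@H](CC#C)OC(C)=O | intermediate
15 | trichloroacetyl chloride | ClC(Cl)(Cl)C(Cl)=O | starting material
16 | dichloroketene | ClC(Cl)=C=O | intermediate
17 | (2R,8S)-8-(tert-butyldimethylsilyloxy)-1-(4,4-dichloro-3-oxocyclobut-1-en-1-yl)tridecan-2-yl acetate | CCCCC[C@H](O[Si](C)(C)C(C)(C)C)CCCCC[C@H](CC1=CC(=O)C1(Cl)Cl)OC(C)=O | intermediate
18 | (2R,8S)-8-(tert-butyldimethylsilyloxy)-1-(3-oxocyclobut-1-en-1-yl)tridecan-2-yl acetate | CCCCC[C@H](O[Si](C)(C)C(C)(C)C)CCCCC[C@H](CC1=CC(=O)C1)OC(C)=O | intermediate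
19 | chloroacetaldehyde dimethyl acetal | COC(CCl)OC | starting material
20 | sodium methoxyacetylide | COC#C[Na] | intermediate
21 | methoxyacetylene | COC#C | intermediate
22 | (2R,8S)-8-(tert-butyldimethylsilyloxy)-1-(4-oxobuta-1,3-dien-2-yl)tridecan-2-yl acetate (vinylketene) | CCCCC[C@H](O[Si](C)(C)C(C)(C)C)CCCCC[C@H](CC(=C)C=C=O)OC(C)=O | intermediate
23 | (4R,10S)-10-(tert-butyldimethylsilyloxy)-2-(2-methoxy-4-oxocyclobut-2-en-1-yl)pentadec-1-en-4-yl acetate (either configuration at the ring CH) | CCCCC[C@H](O[Si](C)(C)C(C)(C)C)CCCCC[C@H](CC(=C)C1C(=O)C=C1OC)OC(C)=O | intermediate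
24 | (2R,8S)-8-(tert-butyldimethylsilyloxy)-1-[(3E)-4-methoxy-6-oxohexa-1,3,5-trien-2-yl]tridecan-2-yl acetate (dienylketene) | CCCCC[C@H](O[Si](C)(C)C(C)(C)C)CCCCC[C@H](CC(=C)/C=C(OC)\C=C=O)OC(C)=O | intermediate
25 | (2R,8S)-8-(tert-butyldimethylsilyloxy)-1-(3-methoxy-5-oxocyclohexa-1,3-dien-1-yl)tridecan-2-yl acetate | CCCCC[C@H](O[Si](C)(C)C(C)(C)C)CCCCC[C@H](CC1=CC(OC)=CC(=O)C1)OC(C)=O | intermediate
26 | (2R,8S)-8-(tert-butyldimethylsilyloxy)-1-(3-hydroxy-5-methoxyphenyl)tridecan-2-yl acetate | CCCCC[C@H](O[Si](C)(C)C(C)(C)C)CCCCC[C@H](Cc1cc(O)cc(OC)c1)OC(C)=O | intermediate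
27 | (2R,8S)-8-hydroxy-1-(3-hydroxy-5-methoxyphenyl)tridecan-2-yl acetate | CCCCC[C@H](O)CCCCC[C@H](Cc1cc(O)cc(OC)c1)OC(C)=O | target

Step count and risks

Total: 12 steps. Longest linear sequence: 11 steps (1 to 27 through steps 1–9, 11 and 12); step 10 is a one-step side branch.

Steps most likely to fail:

1. Step 11. The ketene intermediates may be intercepted by the phenol as it forms, giving aryl ester oligomers. The volatile ynol ether may be lost by evaporation or polymerization before it is consumed, and prolonged heating could induce elimination of acetic acid from the cyclobutenone. The fallback gives up arene construction and attaches a preformed ring; it sets out from chlorohydrin 10 and comes back to the route at 26. Chlorohydrin 10 is closed with powdered NaOH in Et2O to epoxide 12, which is isolated. 3-Bromo-5-methoxyphenol is benzylated with BnBr and K2CO3 in acetone to give 1-(benzyloxy)-3-bromo-5-methoxybenzene F1. Mg in THF converts this bromide into [3-(benzyloxy)-5-methoxyphenyl]magnesium bromide F2. CuI-catalysed opening of 12 at its CH2 carbon by this Grignard reagent should give (2R,8S)-1-[3-(benzyloxy)-5-methoxyphenyl]-8-(tert-butyldimethylsilyloxy)tridecan-2-ol F3. Acetylation with Ac2O, pyridine and DMAP gives (2R,8S)-1-[3-(benzyloxy)-5-methoxyphenyl]-8-(tert-butyldimethylsilyloxy)tridecan-2-yl acetate F4. Hydrogenolysis of the benzyl ether with H2 over Pd/C in EtOAc then delivers 26.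

2. Step 8. Dichloroketene may oligomerize faster than it adds to the unactivated alkyne, and the ZnCl2 formed may strip the silyl ether or activate the acetate. The fallback builds the four-membered ring at the correct oxidation level by a Ghosez keteniminium cycloaddition; it sets out from 14 and comes back to the route at 18. N,N-Dimethylacetamide, Tf2O and 2,4,6-collidine in 1,2-dichloroethane generate N,N-dimethylketeniminium trifluoromethanesulfonate F5. Its [2+2] addition to the alkyne of 14 should give N-{3-[(2R,8S)-2-acetoxy-8-(tert-butyldimethylsilyloxy)tridecyl]cyclobut-2-en-1-ylidene}-N-methylmethanaminium trifluoromethanesulfonate F6. Hydrolysis of this iminium salt with aq. NaHCO3 gives 18. This path uses no zinc and also bypasses the dechlorination of step 9.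

3. Step 5. Competing displacement of chloride or halide exchange at the epichlorohydrin would erode the configurational purity of C2, and Wurtz-type homocoupling would consume the Grignard reagent. The fallback uses a C3 electrophile without a second leaving group; it sets out from bromide 7 through Grignard reagent 9 and comes back to the route at epoxide 12. CuI-catalysed opening of (R)-benzyl glycidyl ether by 9 should give (2R,8S)-1-(benzyloxy)-8-(tert-butyldimethylsilyloxy)tridecan-2-ol F7. Hydrogenolysis with H2 over Pd/C in EtOAc gives (2R,8S)-8-(tert-butyldimethylsilyloxy)tridecane-1,2-diol F8. Selective primary sulfonylation with TsCl, Et3N and catalytic Bu2SnO in CH2Cl2 gives (2R,8S)-8-(tert-butyldimethylsilyloxy)-2-hydroxytridecyl 4-methylbenzenesulfonate F9. Closure with K2CO3 in MeOH gives epoxide 12, which is then treated with 11 as in step 6.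

Further compounds

F1 | step 11 | 1-(benzyloxy)-3-bromo-5-methoxybenzene | COc1cc(Br)cc(OCc2ccccc2)c1
F2 | step 11 | [3-(benzyloxy)-5-methoxyphenyl]magnesium bromide | COc1cc([Mg]Br)cc(OCc2ccccc2)c1
F3 | step 11 | (2R,8S)-1-[3-(benzyloxy)-5-methoxyphenyl]-8-(tert-butyldimethylsilyloxy)tridecan-2-ol | CCCCC[C@H](O[Si](C)(C)C(C)(C)C)CCCCC[C@H](Cc1cc(OCc2ccccc2)cc(OC)c1)O
F4 | step 11 | (2R,8S)-1-[3-(benzyloxy)-5-methoxyphenyl]-8-(tert-butyldimethylsilyloxy)tridecan-2-yl acetate | CCCCC[C@H](O[Si](C)(C)C(C)(C)C)CCCCC[C@H](Cc1cc(OCc2ccccc2)cc(OC)c1)OC(C)=O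
F5 | step 8 | N,N-dimethylketeniminium trifluoromethanesulfonate | C=C=[N+](C)C.[O-]S(=O)(=O)C(F)(F)F
F6 | step 8 | N-{3-[(2R,8S)-2-acetoxy-8-(tert-butyldimethylsilyloxy)tridecyl]cyclobut-2-en-1-ylidene}-N-methylmethanaminium trifluoromethanesulfonate | CCCCC[C@H](O[Si](C)(C)C(C)(C)C)CCCCC[C@H](CC1=CC(=[N+](C)C)C1)OC(C)=O.[O-]S(=O)(=O)C(F)(F)F
F7 | step 5 | (2R,8S)-1-(benzyloxy)-8-(tert-butyldimethylsilyloxy)tridecan-2-ol | CCCCC[C@H](O[Si](C)(C)C(C)(C)C)CCCCC[C@H](COCc1ccccc1)O
F8 | step 5 | (2R,8S)-8-(tert-butyldimethylsilyloxy)tridecane-1,2-diol | CCCCC[C@H](O[Si](C)(C)C(C)(C)C)CCCCC[C@H](CO)O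
F9 | step 5 | (2R,8S)-8-(tert-butyldimethylsilyloxy)-2-hydroxytridecyl 4-methylbenzenesulfonate | CCCCC[C@H](O[Si](C)(C)C(C)(C)C)CCCCC[C@H](COS(=O)(=O)c1ccc(C)cc1)O
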